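(The earlier runs and the new flask were computed from invented constants; noise was put on by code.)

A ratio of ratios was what I looked for: how far the starting complex had gone, set against how far the ligands stood in its favour, folded into one number for a flask that stops short.

| flask | starting complex | incoming ligand | leaving ligand | remark | time |
|---|---|---|---|---|---|
| Thursday's | 0.050 M (fed, over 12 min) | 0.11 M | 0.050 M | run made earlier |  |
| flask | 0.10 M (fed, over 12 min) | 0.110 M | 0.0500 M |  | 3.0 d |

- Thursday's (time / h: starting complex / %, complex with four exchanged / %): 1.33: 40.4, 0.4; 4.00: 33.7, 0.6; 6.00: 32.9, 0.4; 10.0: 31.0, 0.5; 15.0: 32.4, 0.8

(each reading ± 0.5 percentage points)

- the analysis behind the earlier runs scatters by 0.5 percentage points, standard deviation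
- what has gone from starting complex into another species counts as reacted, even if it can come back
- the reaction counts as stopped when no species that holds the starting complex changes by six tenths of a point or more over the second half of the time

- which holds at 3.0 d: what has brought the reaction to rest, or that it has not come to rest (all of the starting complex has reacted / forward and back rates have come level / the incoming ligand has run out first / it is still moving)
- share of the starting complex used up at 3.0 d
- amount of complex with four exchanged if the flask were left three thousand times as long, in percent of the starting complex charged

On Thursday's run the starting complex moved by 0.5 percentage points between 6.00 h and 15.0 h, against a scatter of 0.5 points, and its readings from 6.00 h on average 32.1%. I counted one leaving ligand freed per complex reacted, which made x = 0.0340 M. Thursday's charge of incoming ligand was larger than that x, so I read the plateau as forward and back rates level. The balance at that plateau gave 2.33: the exchange quotient Q, reacted over left of starting complex, times c(leaving ligand) over c(incoming ligand) at rest, an apparent equilibrium constant.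

I held Q for the flask and solved the same balance with its charges, which gave x = 0.0550 M, or 55.0% used up, and I expected rest, since 3.0 d is long against Thursday's 4.00 h. Was one number enough? Not for complex with four exchanged, the small correction: I scaled its Thursday reading by the power 4 of the ligand ratio and got 0.0633%.

The forecast gave forward and back rates have come level, 53% and 0.1%: “This looks like reversible exchange reaching equilibrium, not exhaustion of a reagent”.

The flask ended thus: forward and back rates have come level, with 61.0% used up at 3.0 d and 0.0782% of complex with four exchanged after the long wait.

    complex with two exchanged + incoming ligand ⇌ leaving ligand + complex with three exchanged (K = 0.300, k = 75.0 /M/h)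
    starting complex ⇌ dormant form (K = 0.580, k = 0.100 /h)
    complex with three exchanged + incoming ligand ⇌ leaving ligand + complex with four exchanged (K = 0.0810, k = 7.40 /M/h)
    starting complex + incoming ligand ⇌ leaving ligand + complex with one exchanged (K = 1.20, k = 14.0 /M/h)
    complex with one exchanged + incoming ligand ⇌ leaving ligand + complex with two exchanged (K = 0.650, k = 43.0 /M/h)

My 55.0% fell 6 points short of the flask and the forecast's 53% fell 8 points short, and the flask held dormant form at 22.6% at 3.00 d. One more flask, charged with 0.19 M of incoming ligand, took the same Q: solving gave x = 0.0700 M, or 70.0% used up, and that flask stands at 70.0%, with dormant form at 17.4%.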